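**Assumption:** quinic acid numbering is used (O1 tertiary; O3 and O4 cis; O5 trans to O4 and cis to CO2H). On that numbering the target SMILES is 1,3-di-O-(E)-caffeoyl-(−)-quinic acid, and (−)-quinic acid, caffeic acid and phenylboronic acid are taken as the commercial starting materials.

## Retrosynthetic overview

1. Target ⇐ aqueous-acid unmasking of a 1,3-bis(di-O-acetylcaffeoyl)-1,5-quinide: the γ-lactone opens to CO2H and 5-OH, and four aryl acetates become phenols.
2. C3–O ester ⇐ borinic-acid-templated acylation of the equatorial 3-OH of a 1-O-acyl quinide cis-3,4-diol.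
3. C1–O ester ⇐ quinic acid doubly ring-locked in one dehydration: the γ-lactone (CO2H to O5) and a 1,3,2-dioxaborolane (O3, O4) close together, leaving only the tertiary 1-OH free; boron is released in the same pot.
4. Acyl donor ⇐ caffeic acid, via the diacetate and the acid chloride.
5. Ring order: the cyclohexane and both arenes are bought; the lactone and dioxaborolane rings form together (step 3) and the dioxaborolane is opened again in that step; the lactone is opened last (step 5).

## Route

Step 1
Reactants: 1 caffeic acid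
Product: 2 (E)-3-(3,4-diacetoxyphenyl)prop-2-enoic acid
Conditions: Ac2O (3 equiv), pyridine, 4-(dimethylamino)pyridine (2 mol%), 0 °C → rt; then cold 1 M aq HCl
Reagents that add atoms: acetic anhydride, CC(=O)OC(C)=O
Why: Nucleophilic acyl substitution (O-acetylation) caps both phenols, the transient mixed anhydride at the acid is hydrolysed in the acidic work-up, the E-alkene is untouched and no stereocentre is formed.

Step 2
Reactants: 2 (E)-3-(3,4-diacetoxyphenyl)prop-2-enoic acid
Product: 3 (E)-3-(3,4-diacetoxyphenyl)prop-2-enoyl chloride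
Conditions: (COCl)2 (1.5 equiv), HCONMe2 (cat.), CH2Cl2, 0 °C → rt; evaporate, use crude
Reagents that add atoms: oxalyl chloride, O=C(Cl)C(Cl)=O
Why: Acid chloride formation through the Vilsmeier-type chloroiminium intermediate runs under neutral conditions that leave the aryl acetates and the E-alkene intact, and no stereocentre is formed.

Step 3
Reactants: 4 (−)-quinic acid; 5 phenylboronic acid; 3 (E)-3-(3,4-diacetoxyphenyl)prop-2-enoyl chloride
Product: 8 1-O-[(E)-3,4-diacetoxycinnamoyl]-1,5-quinide, via quinide 3,4-O-phenylboronate 6 (not isolated), via 1-O-acyl quinide 3,4-O-phenylboronate 7 (not isolated)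
Conditions: (a) 5 (1.05 equiv), p-MeC6H4SO3H·H2O (5 mol%), toluene/HCONMe2 5:1, reflux, Dean–Stark, then concentrate; (b) 3 (1.5 equiv), 4-(dimethylamino)pyridine (0.5 equiv), pyridine/CH2Cl2, 0 °C → rt; (c) pinacol (3 equiv), THF/H2O 10:1, rt
Reagents that add atoms: none
Why: Proposed new method: under azeotropic dehydration the acid catalyst closes the γ-lactone between the C1 carboxyl and the cis 5-OH (ring flip makes both axial) while PhB(OH)2 condenses with the only cis-vicinal pair left (3-OH/4-OH) to a 1,3,2-dioxaborolane, so two rings form in one operation and every hydroxyl except the tertiary 1-OH is masked, after which 4-(dimethylamino)pyridine-catalysed acylation by 3 and boronate transesterification to pinacol release diol 8; the closest known reaction types are the one-pot acid-catalysed lactonisation/acetalisation of quinic acid to its 3,4-acetonide 1,5-lactone and the use of cyclic phenylboronates as transient cis-diol protection during acylation of sugars; no stereocentre is formed or inverted because only O–H, O–B and acyl C–O bonds change.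

Step 4
Reactants: 8 1-O-[(E)-3,4-diacetoxycinnamoyl]-1,5-quinide; 3 (E)-3-(3,4-diacetoxyphenyl)prop-2-enoyl chloride
Product: 9 1,3-bis-O-[(E)-3,4-diacetoxycinnamoyl]-1,5-quinide
Conditions: 3 (1.2 equiv), Ph2BOCH2CH2NH2 (10 mol%), i-Pr2NEt (1.5 equiv), MeCN, 0 °C → rt
Reagents that add atoms: none
Why: Borinic-acid-catalysed regioselective acylation of a cis-1,2-diol: the tetracoordinate diphenylborinate chelate of the 3,4-diol is acylated at the equatorial, less hindered O3, while the axial O4 next to the lactone bridge stays free; no stereocentre is formed or touched.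

Step 5
Reactants: 9 1,3-bis-O-[(E)-3,4-diacetoxycinnamoyl]-1,5-quinide
Product: 10 1,3-di-O-[(E)-caffeoyl]-(−)-quinic acid
Conditions: 1 M aq HCl/THF 1:2, rt, argon, dark; reversed-phase (C18) chromatography
Reagents that add atoms: water, O
Why: Acid-catalysed ester hydrolysis cleaves the four aryl acetates and the strained γ-lactone (acyl–oxygen fission, so C5 keeps its configuration) faster than the two conjugated caffeoyl esters, and acidic rather than basic medium suppresses acyl migration from O3 to O4.

## Compound list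

1 | caffeic acid, (E)-3-(3,4-dihydroxyphenyl)prop-2-enoic acid | O=C(O)/C=C/c1ccc(O)c(O)c1 | starting material
2 | (E)-3-(3,4-diacetoxyphenyl)prop-2-enoic acid (di-O-acetylcaffeic acid) | CC(=O)Oc1ccc(/C=C/C(=O)O)cc1OC(C)=O | intermediate
3 | (E)-3-(3,4-diacetoxyphenyl)prop-2-enoyl chloride | CC(=O)Oc1ccc(/C=C/C(=O)Cl)cc1OC(C)=O | intermediate
4 | (−)-quinic acid, (1S,3R,4S,5R)-1,3,4,5-tetrahydroxycyclohexane-1-carboxylic acid | O[C@@H]1C[C@@](O)(C(=O)O)C[C@@H](O)[C@@H]1O | starting material
5 | phenylboronic acid | OB(O)c1ccccc1 | starting material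
6 | 1,5-quinide 3,4-O-phenylboronate: quinic acid γ-lactone (C1 carboxyl to O5) with O3 and O4 bridged by B–Ph, 1-OH free, quinic acid configuration at C1, C3, C4, C5 | c1ccc(cc1)B2O[C@@H]3C[C@]4(O)C[C@@H](OC4=O)[C@@H]3O2 | intermediate
7 | 1-O-[(E)-3,4-diacetoxycinnamoyl]-1,5-quinide 3,4-O-phenylboronate, quinic acid configuration | c1ccc(cc1)B2O[C@@H]3C[C@]4(OC(=O)/C=C/c5ccc(OC(C)=O)c(OC(C)=O)c5)C[C@@H](OC4=O)[C@@H]3O2 | intermediate
8 | 1-O-[(E)-3,4-diacetoxycinnamoyl]-1,5-quinide: γ-lactone with free equatorial 3-OH and axial 4-OH, quinic acid configuration | O[C@@H]1C[C@]2(OC(=O)/C=C/c3ccc(OC(C)=O)c(OC(C)=O)c3)C[C@@H](OC2=O)[C@@H]1O | intermediate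
9 | 1,3-bis-O-[(E)-3,4-diacetoxycinnamoyl]-1,5-quinide: γ-lactone with free axial 4-OH, quinic acid configuration | CC(=O)Oc1ccc(/C=C/C(=O)O[C@@H]2C[C@]3(OC(=O)/C=C/c4ccc(OC(C)=O)c(OC(C)=O)c4)C[C@@H](OC3=O)[C@@H]2O)cc1OC(C)=O | intermediate
10 | 1,3-di-O-[(E)-caffeoyl]-(−)-quinic acid (1,3-dicaffeoylquinic acid) | O=C(/C=C/c1ccc(O)c(O)c1)O[C@@H]1C[C@@](OC(=O)/C=C/c2ccc(O)c(O)c2)(C(=O)O)C[C@@H](O)[C@@H]1O | target

## Step count and risks

Total step count: 5. Longest linear sequence: 5 steps (1 → 2 → 3 → 8 → 9 → 10); counted from quinic acid it is 3 steps.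

The three steps most likely to fail, each with a fallback:

1. **Step 3.** The risks are competing boron chelation of the α-hydroxy acid, incomplete lactonisation, loss of the boronate during the slow acylation of the tertiary hydroxyl, and incomplete boron release. The fallback sets out from 4 and replaces the transient boron template by an isolable acetal. Refluxing 4 with 2,2-dimethoxypropane and p-MeC6H4SO3H·H2O in acetone gives 3,4-O-isopropylidene-1,5-quinide F1. Acylation of its tertiary hydroxyl with 3 (4-(dimethylamino)pyridine, pyridine, CH2Cl2) gives 1-O-[(E)-3,4-diacetoxycinnamoyl]-3,4-O-isopropylidene-1,5-quinide F2. Removal of the acetonide with CF3CO2H/H2O 9:1 at 0 °C, with lactone and aryl acetates retained, comes back to the route at 8.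

2. **Step 4.** The risks are imperfect O3 over O4 selectivity, over-acylation, and O3 to O4 acyl migration under the amine base. The fallback sets out from 4 and removes the need for any regiodifferentiation by locking the trans-4,5-diol. Butane-2,3-dione, HC(OMe)3, MeOH and camphor-10-sulfonic acid at reflux give methyl 4,5-O-(2,3-dimethoxybutane-2,3-diyl)quinate F3, in which only O1 and O3 (syn-diaxial) are free. Exhaustive acylation with 3 (3 equiv, 4-(dimethylamino)pyridine, pyridine, 40 °C) gives methyl 1,3-bis-O-[(E)-3,4-diacetoxycinnamoyl]-4,5-O-(2,3-dimethoxybutane-2,3-diyl)quinate F4. Prolonged 1 M aq HCl/THF then removes the diacetal, the four acetates and the methyl ester (the slow stage, helped by transient lactonisation onto the freed 5-OH) and comes back to the route at 10.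

3. **Step 5.** The risk is that the long acid exposure needed for four aryl acetates also hydrolyses a caffeoyl ester or leaves lactone unopened. The fallback sets out from 9 and separates the two tasks. Neutral chemoselective cleavage of the aryl acetates with NH4OAc in MeOH/H2O at rt gives 1,3-di-O-[(E)-caffeoyl]-1,5-quinide F5. A short treatment with dilute aq HCl/THF, now needed only for the lactone, comes back to the route at 10.

## Further compounds

F1 | step 3 | 3,4-O-isopropylidene-1,5-quinide | CC1(C)O[C@@H]2C[C@]3(O)C[C@@H](OC3=O)[C@@H]2O1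
F2 | step 3 | 1-O-[(E)-3,4-diacetoxycinnamoyl]-3,4-O-isopropylidene-1,5-quinide | CC1(C)O[C@@H]2C[C@]3(OC(=O)/C=C/c4ccc(OC(C)=O)c(OC(C)=O)c4)C[C@@H](OC3=O)[C@@H]2O1
F3 | step 4 | methyl 4,5-O-[(2S,3S)-2,3-dimethoxybutane-2,3-diyl]quinate | O[C@@H]1C[C@@](O)(C(=O)OC)C[C@H]2O[C@](C)(OC)[C@@](C)(OC)O[C@H]12
F4 | step 4 | methyl 1,3-bis-O-[(E)-3,4-diacetoxycinnamoyl]-4,5-O-[(2S,3S)-2,3-dimethoxybutane-2,3-diyl]quinate | CC(=O)Oc1ccc(/C=C/C(=O)O[C@@H]2C[C@@](OC(=O)/C=C/c3ccc(OC(C)=O)c(OC(C)=O)c3)(C(=O)OC)C[C@H]4O[C@](C)(OC)[C@@](C)(OC)O[C@H]24)cc1OC(C)=O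
F5 | step 5 | 1,3-di-O-[(E)-caffeoyl]-1,5-quinide | O=C(/C=C/c1ccc(O)c(O)c1)O[C@@H]1C[C@]2(OC(=O)/C=C/c3ccc(O)c(O)c3)C[C@@H](OC2=O)[C@@H]1O
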